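**Strategy**

Ring A, the hexasubstituted benzene in which oxygens on C2′, C4′ and C6′ alternate with the isobutyryl carbon (C1′), the bridging CH2 (C3′) and the prenyl group (C5′), is disconnected at C1′–C2′ and C5′–C6′. A thermal cyclobutenone–silyloxyalkyne benzannulation makes both bonds and closes ring A in one neutral operation, sparing the base-labile triacyl quaternary carbon of ring B. Its precursor is a 2-prenyl-3-silyloxycyclobutenone that carries the (S)-configured ring B dienone, masked as a bis(methoxymethyl) enol ether, on a CH2 at C4; the partner alkyne holds the isobutyryl carbon as a dioxolane. Methoxymethyl rather than methyl enol ethers let ring B be unmasked by mild acid.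

Key step: step 14

Remark: the quaternary carbon of ring B is formed racemic and the (S) enantiomer is selected by chromatography; which fraction is (S) is assumed to be established once, by X-ray or ECD analysis of 14, before it is carried on.

**Route**

Step 1
Reactants: 1 4-methylbenzene-1,3-diol
Product: 2 2,4-bis(methoxymethoxy)-1-methylbenzene
Conditions: MOMCl (2.5 equiv), i-Pr2NEt, CH2Cl2, 0 °C → rt
Reagents that add atoms: chloromethyl methyl ether, COCCl
Why: Williamson-type O-alkylation of both phenols gives the bis(methoxymethyl) ether, which directs the lithiation of step 2, tolerates dissolving metal and is later removable from ring B with mild acid.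

Step 2
Reactants: 2 2,4-bis(methoxymethoxy)-1-methylbenzene; 3 N-methoxy-N,2-dimethylpropanamide
Product: 5 1-[2,6-bis(methoxymethoxy)-3-methylphenyl]-2-methylpropan-1-one, via aryllithium 4 (not isolated)
Conditions: n-BuLi, TMEDA, THF, 0 °C; then 3, −78 °C → rt; aq. NH4Cl
Reagents that add atoms: none
Why: Directed ortho-metalation at the carbon flanked by both acetal oxygens, followed by Weinreb ketone synthesis, whose chelated tetrahedral adduct prevents a second addition.

Step 3
Reactants: 5 1-[2,6-bis(methoxymethoxy)-3-methylphenyl]-2-methylpropan-1-one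
Product: 6 1-[3-bromo-2,6-bis(methoxymethoxy)-5-methylphenyl]-2-methylpropan-1-one
Conditions: NBS, MeCN, 0 °C → rt, dark
Reagents that add atoms: N-bromosuccinimide, BrN1C(=O)CCC1=O
Why: Electrophilic aromatic bromination at the only free carbon that is ortho to one alkoxy group and para to the other; the remaining free carbon is meta to both.

Step 4
Reactants: 6 1-[3-bromo-2,6-bis(methoxymethoxy)-5-methylphenyl]-2-methylpropan-1-one; 7 (3-ethoxy-3-oxopropyl)zinc bromide
Product: 8 ethyl 3-[2,4-bis(methoxymethoxy)-5-methyl-3-(2-methylpropanoyl)phenyl]propanoate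
Conditions: Pd(OAc)2 (cat.), SPhos (cat.), THF, 50 °C
Reagents that add atoms: none
Why: Negishi cross-coupling of a zinc homoenolate with the aryl bromide, an organometallic mild enough to leave the hindered ketone and the acetals alone.

Step 5
Reactants: 8 ethyl 3-[2,4-bis(methoxymethoxy)-5-methyl-3-(2-methylpropanoyl)phenyl]propanoate
Product: 9 3-[2,4-bis(methoxymethoxy)-5-methyl-3-(2-methylpropanoyl)phenyl]propanoic acid
Conditions: LiOH·H2O, THF–MeOH–H2O, rt; then 0.5 M HCl to pH 4, 0 °C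
Reagents that add atoms: lithium hydroxide, [Li+].[OH-]
Why: Saponification at the robust aromatic stage, so that the side chain enters the dissolving-metal step as an inert carboxylate and no ester has to be cleaved once ring B is base-sensitive.

Step 6
Reactants: 9 3-[2,4-bis(methoxymethoxy)-5-methyl-3-(2-methylpropanoyl)phenyl]propanoic acid; 10 1-bromo-3-methylbut-2-ene (prenyl bromide)
Product: 12 rac-3-[2,4-bis(methoxymethoxy)-5-methyl-3-(3-methylbut-2-en-1-yl)-3-(2-methylpropanoyl)cyclohexa-1,4-dien-1-yl]propanoic acid, via dipotassium dienolate 11 (not isolated)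
Conditions: KOt-Bu (1.0 equiv), THF; K (2.2 equiv), NH3–THF, −78 °C; LiBr; then 10, −78 °C; NH4Cl; NaH2PO4 buffer (pH 5), 0 °C
Reagents that add atoms: none
Why: Birch reduction–alkylation of an aryl ketone, in which two electrons from potassium and para protonation by the one equivalent of tert-butanol (released when KOt-Bu forms the carboxylate) give cross-conjugated dienolate 11, which prenyl bromide should alkylate at the acyl-bearing carbon; the quaternary stereocenter forms without a controlling element, hence racemic, and the (S) enantiomer is selected in step 8.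

Step 7
Reactants: 12 rac-3-[2,4-bis(methoxymethoxy)-5-methyl-3-(3-methylbut-2-en-1-yl)-3-(2-methylpropanoyl)cyclohexa-1,4-dien-1-yl]propanoic acid
Product: 13 rac-3-[2,4-bis(methoxymethoxy)-5-methyl-3-(3-methylbut-2-en-1-yl)-3-(2-methylpropanoyl)-6-oxocyclohexa-1,4-dien-1-yl]propanoic acid
Conditions: (C5H5NH)2Cr2O7, t-BuOOH (in decane), Celite, PhH, 10 °C → rt; used on crude 12
Reagents that add atoms: tert-butyl hydroperoxide, CC(C)(C)OO
Why: Allylic oxidation by t-BuOOH mediated by hexavalent chromium (the dichromate transfers oxygen, the hydroperoxide is the terminal oxidant) should attack the doubly allylic ring CH2, the weakest C–H bond, and give the cross-conjugated dienone, which cannot aromatize because C3 is quaternary and whose enol ethers are now acid-tolerant vinylogous esters.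

Step 8
Reactants: 13 rac-3-[2,4-bis(methoxymethoxy)-5-methyl-3-(3-methylbut-2-en-1-yl)-3-(2-methylpropanoyl)-6-oxocyclohexa-1,4-dien-1-yl]propanoic acid
Product: 14 3-[(3S)-2,4-bis(methoxymethoxy)-5-methyl-3-(3-methylbut-2-en-1-yl)-3-(2-methylpropanoyl)-6-oxocyclohexa-1,4-dien-1-yl]propanoic acid
Conditions: preparative SFC, amylose tris(3,5-dimethylphenylcarbamate) phase, CO2–i-PrOH, 35 °C; (S) fraction collected
Reagents that add atoms: none
Why: Resolution by chromatography on a chiral stationary phase, which changes no bond and fixes the only stereocenter of the target; being quaternary and non-enolizable, it cannot be scrambled afterwards.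

Step 9
Reactants: 15 4-methylpent-3-enoic acid
Product: 16 methyl 4-methylpent-3-enoate
Conditions: MeI, KHCO3, DMF, rt
Reagents that add atoms: iodomethane, CI
Why: Carboxylate SN2 alkylation gives the ester without acid, which would lactonize this β,γ-unsaturated acid.

Step 10
Reactants: 16 methyl 4-methylpent-3-enoate
Product: 18 [(5-methylhex-4-en-1-yn-1-yl)oxy]tri(propan-2-yl)silane, via lithium ynolate 17 (not isolated)
Conditions: CH2Br2, lithium 2,2,6,6-tetramethylpiperidide (2.2 equiv), THF, −78 °C; then n-BuLi, −78 → 25 °C; then i-Pr3SiCl, −78 °C → rt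
Reagents that add atoms: dibromomethane, BrCBr; chlorotri(propan-2-yl)silane, CC(C)[Si](Cl)(C(C)C)C(C)C
Why: Kowalski ester homologation stopped at the ynolate: LiCHBr2 adds to the ester, bromine–lithium exchange on the dibromo enolate triggers the 1,2-shift of the prenyl group to ynolate 17, and the bulky silyl chloride silylates it on oxygen.

Step 11
Reactants: 14 3-[(3S)-2,4-bis(methoxymethoxy)-5-methyl-3-(3-methylbut-2-en-1-yl)-3-(2-methylpropanoyl)-6-oxocyclohexa-1,4-dien-1-yl]propanoic acid; 18 [(5-methylhex-4-en-1-yn-1-yl)oxy]tri(propan-2-yl)silane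
Product: 21 4-{[(3S)-2,4-bis(methoxymethoxy)-5-methyl-3-(3-methylbut-2-en-1-yl)-3-(2-methylpropanoyl)-6-oxocyclohexa-1,4-dien-1-yl]methyl}-2-(3-methylbut-2-en-1-yl)-3-{[tri(propan-2-yl)silyl]oxy}cyclobut-2-en-1-one (both C4 epimers), via acid chloride 19 (not isolated), via ketene 20 (not isolated)
Conditions: 1-chloro-N,N,2-trimethylprop-1-en-1-amine, CH2Cl2, 0 °C; then slow addition to 18 (2 equiv) and Et3N, CH2Cl2, rt; rapid chromatography on Et3N-deactivated silica
Reagents that add atoms: none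
Why: Ketene–ynol ether (2+2) cycloaddition: the acid chloride, made without HCl by the chloroenamine, is dehydrochlorinated to aldoketene 20, whose carbonyl carbon is attacked by the prenyl-bearing carbon of 18, so prenyl should land on C2 and the silyloxy group on C3; the new C4 stereocenter is uncontrolled and irrelevant because it is lost in step 14.

Step 12
Reactants: 22 ethyl 3-methyl-2-oxobutanoate
Product: 23 ethyl 2-(propan-2-yl)-1,3-dioxolane-2-carboxylate
Conditions: Me3SiOCH2CH2OSiMe3, Me3SiOTf (cat.), CH2Cl2, −78 °C → rt; pyridine quench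
Reagents that add atoms: 1,2-bis(trimethylsilyloxy)ethane, C[Si](C)(C)OCCO[Si](C)(C)C
Why: Noyori ketalization converts the hindered but electrophilic α-keto group under aprotic conditions that cannot transesterify the ester with the glycol.

Step 13
Reactants: 23 ethyl 2-(propan-2-yl)-1,3-dioxolane-2-carboxylate
Product: 25 2-(propan-2-yl)-2-({[tri(propan-2-yl)silyl]oxy}ethynyl)-1,3-dioxolane, via lithium ynolate 24 (not isolated)
Conditions: CH2Br2, lithium 2,2,6,6-tetramethylpiperidide (2.2 equiv), THF, −78 °C; then n-BuLi, −78 → 25 °C; then i-Pr3SiCl, −78 °C → rt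
Reagents that add atoms: dibromomethane, BrCBr; chlorotri(propan-2-yl)silane, CC(C)[Si](Cl)(C(C)C)C(C)C
Why: Kowalski ester homologation to the ynolate, the ester having no α-hydrogen and being activated by its two α-oxygens, followed by O-silylation with the bulky silyl chloride.

Step 14
Reactants: 21 4-{[(3S)-2,4-bis(methoxymethoxy)-5-methyl-3-(3-methylbut-2-en-1-yl)-3-(2-methylpropanoyl)-6-oxocyclohexa-1,4-dien-1-yl]methyl}-2-(3-methylbut-2-en-1-yl)-3-{[tri(propan-2-yl)silyl]oxy}cyclobut-2-en-1-one; 25 2-(propan-2-yl)-2-({[tri(propan-2-yl)silyl]oxy}ethynyl)-1,3-dioxolane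
Product: 30 (4S)-2-{[2-hydroxy-5-(3-methylbut-2-en-1-yl)-3-[2-(propan-2-yl)-1,3-dioxolan-2-yl]-4,6-bis{[tri(propan-2-yl)silyl]oxy}phenyl]methyl}-3,5-bis(methoxymethoxy)-6-methyl-4-(3-methylbut-2-en-1-yl)-4-(2-methylpropanoyl)cyclohexa-2,5-dien-1-one, via vinylketene 26 (not isolated), via 2-vinylcyclobutenone 27 (not isolated), via dienylketene 28 (not isolated), via cyclohexa-2,4-dienone 29 (not isolated)
Conditions: 25 (2 equiv), PhMe (0.2 M), 80 °C then 110 °C, sealed tube, Ar
Reagents that add atoms: none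
Why: Heat should open cyclobutenone 21 by four-electron conrotatory cleavage of C1–C4 to vinylketene 26, the C4 alkyl group turning outward so that no 1,5-hydrogen shift drains it; the ketene C=C then adds alkyne 25 in a (2+2) cycloaddition, 2-vinylcyclobutenone 27 opens to dienylketene 28, and 28 closes to cyclohexadienone 29, which tautomerizes to phenol 30. This is the Danheiser benzannulation in its silyloxyalkyne form, and 21 is the kind of 3-silyloxycyclobutenone that ketene–silyloxyalkyne cycloadditions supply. Ring A is closed by a thermal disrotatory six-electron electrocyclization that re-forms C2′–C3′ (the old C1–C4 bond) after the (2+2) step has made C1′–C2′ and C5′–C6′. No stereocenter is created: the sp3 carbons of 21, 27 and 29 all end in the aromatic ring, so both C4 epimers of 21 converge, and the (S) carbon of ring B is a spectator. The step needs the regiochemistry of the (2+2) addition, which the silyloxy group secures by making the dioxolane-bearing alkyne carbon the nucleophile toward the ketene carbonyl carbon, and it needs chemoselectivity over the prenyl groups and the ring B dienone, which the far more ketenophilic silyloxyalkyne, used in excess, should secure. The medium is neutral and aprotic, so the triacyl carbon of ring B, the acetals and the silyl ethers should pass unchanged.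

Step 15
Reactants: 30 (the benzannulation product)
Product: 31 (4S)-3,5-dihydroxy-2-{[2-hydroxy-5-(3-methylbut-2-en-1-yl)-3-(2-methylpropanoyl)-4,6-bis{[tri(propan-2-yl)silyl]oxy}phenyl]methyl}-6-methyl-4-(3-methylbut-2-en-1-yl)-4-(2-methylpropanoyl)cyclohexa-2,5-dien-1-one
Conditions: 1 M aq. HCl, THF, 0 °C → rt
Reagents that add atoms: water, O
Why: Acid-catalyzed acetal hydrolysis, in which the benzylic dioxolane ionizes readily on the electron-rich ring and the two vinylogous methoxymethyl esters cleave like acylals, while the aryl silyl ethers stay on and cover both oxygens next to the ring A prenyl group, blocking chroman formation; the released formaldehyde finds no unsubstituted nucleophilic carbon.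

Step 16
Reactants: 31 (the bis-silyl ether)
Product: 32 (4S)-3,5-dihydroxy-2-{[2,4,6-trihydroxy-3-(3-methylbut-2-en-1-yl)-5-(2-methylpropanoyl)phenyl]methyl}-6-methyl-4-(3-methylbut-2-en-1-yl)-4-(2-methylpropanoyl)cyclohexa-2,5-dien-1-one (target)
Conditions: n-Bu4NF (2.5 equiv), AcOH (2.5 equiv), THF, 0 °C; pH 4 buffer work-up
Reagents that add atoms: none
Why: Fluoride-induced cleavage of the two aryl silyl ethers under acetic acid buffering; ring B is by now a vinylogous acid present as its unreactive enolate, so neither retro-Claisen cleavage nor exchange at the methylene bridge is expected, and the quaternary (S) center is untouched.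

**Compound list**

1 | 4-methylbenzene-1,3-diol | Cc1ccc(O)cc1O | starting material
2 | 2,4-bis(methoxymethoxy)-1-methylbenzene | Cc1ccc(OCOC)cc1OCOC | intermediate
3 | N-methoxy-N,2-dimethylpropanamide | CC(C)C(=O)N(C)OC | starting material
4 | [2,6-bis(methoxymethoxy)-3-methylphenyl]lithium | [Li]c1c(OCOC)ccc(C)c1OCOC | intermediate
5 | 1-[2,6-bis(methoxymethoxy)-3-methylphenyl]-2-methylpropan-1-one | CC(C)C(=O)c1c(OCOC)ccc(C)c1OCOC | intermediate
6 | 1-[3-bromo-2,6-bis(methoxymethoxy)-5-methylphenyl]-2-methylpropan-1-one | CC(C)C(=O)c1c(OCOC)c(Br)cc(C)c1OCOC | intermediate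
7 | (3-ethoxy-3-oxopropyl)zinc bromide | CCOC(=O)CC[Zn]Br | starting material
8 | ethyl 3-[2,4-bis(methoxymethoxy)-5-methyl-3-(2-methylpropanoyl)phenyl]propanoate | CCOC(=O)CCc1cc(C)c(OCOC)c(C(=O)C(C)C)c1OCOC | intermediate
9 | 3-[2,4-bis(methoxymethoxy)-5-methyl-3-(2-methylpropanoyl)phenyl]propanoic acid | OC(=O)CCc1cc(C)c(OCOC)c(C(=O)C(C)C)c1OCOC | intermediate
10 | 1-bromo-3-methylbut-2-ene (prenyl bromide) | CC(C)=CCBr | starting material
11 | dipotassium 3-[2,4-bis(methoxymethoxy)-5-methyl-3-(2-methyl-1-oxidopropylidene)cyclohexa-1,4-dien-1-yl]propanoate | CC(C)C([O-])=C1C(OCOC)=C(C)CC(CCC(=O)[O-])=C1OCOC.[K+].[K+] | intermediate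
12 | rac-3-[2,4-bis(methoxymethoxy)-5-methyl-3-(3-methylbut-2-en-1-yl)-3-(2-methylpropanoyl)cyclohexa-1,4-dien-1-yl]propanoic acid | OC(=O)CCC1=C(OCOC)C(CC=C(C)C)(C(=O)C(C)C)C(OCOC)=C(C)C1 | intermediate
13 | rac-3-[2,4-bis(methoxymethoxy)-5-methyl-3-(3-methylbut-2-en-1-yl)-3-(2-methylpropanoyl)-6-oxocyclohexa-1,4-dien-1-yl]propanoic acid | OC(=O)CCC1=C(OCOC)C(CC=C(C)C)(C(=O)C(C)C)C(OCOC)=C(C)C1=O | intermediate
14 | 3-[(3S)-2,4-bis(methoxymethoxy)-5-methyl-3-(3-methylbut-2-en-1-yl)-3-(2-methylpropanoyl)-6-oxocyclohexa-1,4-dien-1-yl]propanoic acid | OC(=O)CCC1=C(OCOC)[C@@](CC=C(C)C)(C(=O)C(C)C)C(OCOC)=C(C)C1=O | intermediate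
15 | 4-methylpent-3-enoic acid | CC(C)=CCC(O)=O | starting material
16 | methyl 4-methylpent-3-enoate | COC(=O)CC=C(C)C | intermediate
17 | lithium 5-methylhex-4-en-1-yn-1-olate | CC(C)=CCC#C[O-].[Li+] | intermediate
18 | [(5-methylhex-4-en-1-yn-1-yl)oxy]tri(propan-2-yl)silane | CC(C)=CCC#CO[Si](C(C)C)(C(C)C)C(C)C | intermediate
19 | 3-[(3S)-ring B]propanoyl chloride (acid chloride of 14) | ClC(=O)CCC1=C(OCOC)[C@@](CC=C(C)C)(C(=O)C(C)C)C(OCOC)=C(C)C1=O | intermediate
20 | aldoketene from 19, (ring B)CH2CH=C=O | O=C=CCC1=C(OCOC)[C@@](CC=C(C)C)(C(=O)C(C)C)C(OCOC)=C(C)C1=O | intermediate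
21 | 4-{[(3S)-2,4-bis(methoxymethoxy)-5-methyl-3-(3-methylbut-2-en-1-yl)-3-(2-methylpropanoyl)-6-oxocyclohexa-1,4-dien-1-yl]methyl}-2-(3-methylbut-2-en-1-yl)-3-{[tri(propan-2-yl)silyl]oxy}cyclobut-2-en-1-one, both C4 epimers | O=C1C(CC=C(C)C)=C(O[Si](C(C)C)(C(C)C)C(C)C)C1CC1=C(OCOC)[C@@](CC=C(C)C)(C(=O)C(C)C)C(OCOC)=C(C)C1=O | intermediate
22 | ethyl 3-methyl-2-oxobutanoate | CCOC(=O)C(=O)C(C)C | starting material
23 | ethyl 2-(propan-2-yl)-1,3-dioxolane-2-carboxylate | CCOC(=O)C1(C(C)C)OCCO1 | intermediate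
24 | lithium 2-[2-(propan-2-yl)-1,3-dioxolan-2-yl]ethyn-1-olate | CC(C)C1(OCCO1)C#C[O-].[Li+] | intermediate
25 | 2-(propan-2-yl)-2-({[tri(propan-2-yl)silyl]oxy}ethynyl)-1,3-dioxolane | CC(C)C1(OCCO1)C#CO[Si](C(C)C)(C(C)C)C(C)C | intermediate
26 | vinylketene from 21: 2-prenyl-3-silyloxy-5-(ring B)penta-1,3-dien-1-one, C3=C4 with CH2 cis to OSi | O=C=C(CC=C(C)C)\C(O[Si](C(C)C)(C(C)C)C(C)C)=C\CC1=C(OCOC)[C@@](CC=C(C)C)(C(=O)C(C)C)C(OCOC)=C(C)C1=O | intermediate
27 | (2+2) adduct: 2-(dioxolanyl)-3-silyloxy-4-prenyl-4-[1-silyloxy-3-(ring B)prop-1-enyl]cyclobut-2-en-1-one | O=C1C(C2(C(C)C)OCCO2)=C(O[Si](C(C)C)(C(C)C)C(C)C)C1(CC=C(C)C)\C(O[Si](C(C)C)(C(C)C)C(C)C)=C\CC1=C(OCOC)[C@@](CC=C(C)C)(C(=O)C(C)C)C(OCOC)=C(C)C1=O | intermediate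
28 | dienylketene: 2-(dioxolanyl)-3,5-bis(silyloxy)-4-prenyl-7-(ring B)hepta-1,3,5-trien-1-one | O=C=C(C1(C(C)C)OCCO1)\C(O[Si](C(C)C)(C(C)C)C(C)C)=C(CC=C(C)C)/C(O[Si](C(C)C)(C(C)C)C(C)C)=C/CC1=C(OCOC)[C@@](CC=C(C)C)(C(=O)C(C)C)C(OCOC)=C(C)C1=O | intermediate
29 | 2-(dioxolanyl)-4-prenyl-3,5-bis(silyloxy)-6-[(ring B)methyl]cyclohexa-2,4-dien-1-one | O=C1C(C2(C(C)C)OCCO2)=C(O[Si](C(C)C)(C(C)C)C(C)C)C(CC=C(C)C)=C(O[Si](C(C)C)(C(C)C)C(C)C)C1CC1=C(OCOC)[C@@](CC=C(C)C)(C(=O)C(C)C)C(OCOC)=C(C)C1=O | intermediate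
30 | (4S)-2-{[2-hydroxy-5-(3-methylbut-2-en-1-yl)-3-[2-(propan-2-yl)-1,3-dioxolan-2-yl]-4,6-bis{[tri(propan-2-yl)silyl]oxy}phenyl]methyl}-3,5-bis(methoxymethoxy)-6-methyl-4-(3-methylbut-2-en-1-yl)-4-(2-methylpropanoyl)cyclohexa-2,5-dien-1-one | CC(C)=CCc1c(O[Si](C(C)C)(C(C)C)C(C)C)c(CC2=C(OCOC)[C@@](CC=C(C)C)(C(=O)C(C)C)C(OCOC)=C(C)C2=O)c(O)c(C2(C(C)C)OCCO2)c1O[Si](C(C)C)(C(C)C)C(C)C | intermediate
31 | (4S)-3,5-dihydroxy-2-{[2-hydroxy-5-(3-methylbut-2-en-1-yl)-3-(2-methylpropanoyl)-4,6-bis{[tri(propan-2-yl)silyl]oxy}phenyl]methyl}-6-methyl-4-(3-methylbut-2-en-1-yl)-4-(2-methylpropanoyl)cyclohexa-2,5-dien-1-one | CC(C)=CCc1c(O[Si](C(C)C)(C(C)C)C(C)C)c(CC2=C(O)[C@@](CC=C(C)C)(C(=O)C(C)C)C(O)=C(C)C2=O)c(O)c(C(=O)C(C)C)c1O[Si](C(C)C)(C(C)C)C(C)C | intermediate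
32 | (4S)-3,5-dihydroxy-2-{[2,4,6-trihydroxy-3-(3-methylbut-2-en-1-yl)-5-(2-methylpropanoyl)phenyl]methyl}-6-methyl-4-(3-methylbut-2-en-1-yl)-4-(2-methylpropanoyl)cyclohexa-2,5-dien-1-one | CC(C)=CCc1c(O)c(CC2=C(O)[C@@](CC=C(C)C)(C(=O)C(C)C)C(O)=C(C)C2=O)c(O)c(C(=O)C(C)C)c1O | target

**Step count**

Total: 16 steps. Longest linear sequence: 12 steps (steps 1–8, 11, 14, 15, 16). Steps 9–10 and 12–13 make the two alkynes.

**Steps most likely to fail**

Step 14. Capture of vinylketene 26 by alkyne 25 may be slow, because the attacking alkyne carbon carries a quaternary ketal carbon and the arene being formed is hexasubstituted with two bulky silyl ethers; the vinylketene would then re-close, dimerize or decay by hydrogen shift. The fallback exchanges the roles of the two alkynes. It sets out from acid 14. Ketene 20, generated as in step 11, is captured at room temperature by the hindered alkyne 25 and should give 4-{[(3S)-2,4-bis(methoxymethoxy)-5-methyl-3-(3-methylbut-2-en-1-yl)-3-(2-methylpropanoyl)-6-oxocyclohexa-1,4-dien-1-yl]methyl}-2-[2-(propan-2-yl)-1,3-dioxolan-2-yl]-3-{[tri(propan-2-yl)silyl]oxy}cyclobut-2-en-1-one F1. Heating F1 with the unhindered alkyne 18 in toluene then forms C1′–C6′ and C4′–C5′ instead and should give the isomeric arene (4S)-2-{[2-hydroxy-3-(3-methylbut-2-en-1-yl)-5-[2-(propan-2-yl)-1,3-dioxolan-2-yl]-4,6-bis{[tri(propan-2-yl)silyl]oxy}phenyl]methyl}-3,5-bis(methoxymethoxy)-6-methyl-4-(3-methylbut-2-en-1-yl)-4-(2-methylpropanoyl)cyclohexa-2,5-dien-1-one F2. Aqueous HCl in THF as in step 15 should give (4S)-3,5-dihydroxy-2-{[2-hydroxy-3-(3-methylbut-2-en-1-yl)-5-(2-methylpropanoyl)-4,6-bis{[tri(propan-2-yl)silyl]oxy}phenyl]methyl}-6-methyl-4-(3-methylbut-2-en-1-yl)-4-(2-methylpropanoyl)cyclohexa-2,5-dien-1-one F3, and buffered n-Bu4NF as in step 16 comes back to the route at target 32.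

Step 6. In liquid ammonia the hindered dienolate may be prenylated on oxygen, or prenyl bromide may be consumed by ammonia and by the carboxylate before C-alkylation; over-reduction at the twisted carbonyl group would add to the loss. The fallback separates reduction from alkylation. It sets out from acid 9. Birch reduction (KOt-Bu, K, NH3–THF, −78 °C) quenched with NH4Cl should give the dihydro ketone rac-3-[2,4-bis(methoxymethoxy)-5-methyl-3-(2-methylpropanoyl)cyclohexa-1,4-dien-1-yl]propanoic acid F4. Its dianion, formed with KN(SiMe3)2 (2.2 equiv) in THF at −78 °C, is then C-alkylated with prenyl bromide 10 as an ordinary enolate alkylation under aprotic conditions, which comes back to the route at 12.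

Step 13. Addition of LiCHBr2 to the hindered ester, or the 1,2-shift of the tertiary ketal carbon in the carbenoid, may be too slow, so that the carbenoid decomposes before the ynolate forms. The fallback makes the ynolate by oxidation of an acetylide. It sets out from ester 23. Reduction with i-Bu2AlH (CH2Cl2, −78 °C) should give 2-(propan-2-yl)-1,3-dioxolane-2-carbaldehyde F5. Ohira–Bestmann homologation (dimethyl (1-diazo-2-oxopropyl)phosphonate, K2CO3, MeOH) should give 2-ethynyl-2-(propan-2-yl)-1,3-dioxolane F6. Its lithium acetylide (n-BuLi, THF, −78 °C) is oxidized with LiOOt-Bu (from t-BuOOH and LiN(SiMe3)2) and the ynolate 24 is silylated with i-Pr3SiOTf, which comes back to the route at 25.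

**Further compounds**

F1 | step 14 | 4-{[(3S)-2,4-bis(methoxymethoxy)-5-methyl-3-(3-methylbut-2-en-1-yl)-3-(2-methylpropanoyl)-6-oxocyclohexa-1,4-dien-1-yl]methyl}-2-[2-(propan-2-yl)-1,3-dioxolan-2-yl]-3-{[tri(propan-2-yl)silyl]oxy}cyclobut-2-en-1-one | O=C1C(C2(C(C)C)OCCO2)=C(O[Si](C(C)C)(C(C)C)C(C)C)C1CC1=C(OCOC)[C@@](CC=C(C)C)(C(=O)C(C)C)C(OCOC)=C(C)C1=O
F2 | step 14 | (4S)-2-{[2-hydroxy-3-(3-methylbut-2-en-1-yl)-5-[2-(propan-2-yl)-1,3-dioxolan-2-yl]-4,6-bis{[tri(propan-2-yl)silyl]oxy}phenyl]methyl}-3,5-bis(methoxymethoxy)-6-methyl-4-(3-methylbut-2-en-1-yl)-4-(2-methylpropanoyl)cyclohexa-2,5-dien-1-one | CC(C)=CCc1c(O)c(CC2=C(OCOC)[C@@](CC=C(C)C)(C(=O)C(C)C)C(OCOC)=C(C)C2=O)c(O[Si](C(C)C)(C(C)C)C(C)C)c(C2(C(C)C)OCCO2)c1O[Si](C(C)C)(C(C)C)C(C)C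
F3 | step 14 | (4S)-3,5-dihydroxy-2-{[2-hydroxy-3-(3-methylbut-2-en-1-yl)-5-(2-methylpropanoyl)-4,6-bis{[tri(propan-2-yl)silyl]oxy}phenyl]methyl}-6-methyl-4-(3-methylbut-2-en-1-yl)-4-(2-methylpropanoyl)cyclohexa-2,5-dien-1-one | CC(C)=CCc1c(O)c(CC2=C(O)[C@@](CC=C(C)C)(C(=O)C(C)C)C(O)=C(C)C2=O)c(O[Si](C(C)C)(C(C)C)C(C)C)c(C(=O)C(C)C)c1O[Si](C(C)C)(C(C)C)C(C)C
F4 | step 6 | rac-3-[2,4-bis(methoxymethoxy)-5-methyl-3-(2-methylpropanoyl)cyclohexa-1,4-dien-1-yl]propanoic acid | OC(=O)CCC1=C(OCOC)C(C(=O)C(C)C)C(OCOC)=C(C)C1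
F5 | step 13 | 2-(propan-2-yl)-1,3-dioxolane-2-carbaldehyde | CC(C)C1(C=O)OCCO1
F6 | step 13 | 2-ethynyl-2-(propan-2-yl)-1,3-dioxolane | CC(C)C1(C#C)OCCO1
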